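**Retrosynthetic overview**
1. C1 comes from a Colvin homologation, C2–C3 from an E-selective cross-metathesis, and the C4–C5 bond from Cu-catalysed vinylation of an epoxy triflate; no olefination of a sugar-derived aldehyde is used.
2. The oxirane is the second ring and is made late, by Sharpless epoxidation of a Z-allylic alcohol that is itself made by catalytic Z-selective cross-metathesis on the dibrominated core.
3. Both C–Br bonds come from SN2 inversion of carbinols: C9–OH from a chelation-controlled allylation, C12–OH from an aldol.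
4. The oxolane is the first ring and is not made by haloetherification or hydroxy-epoxide opening. It comes from an organocatalytic chloro-aldol (C11–C12), a 1,3-anti reduction and an SN2 cycloetherification (O–C13) that fixes the 2,5-cis geometry stereospecifically.
5. Ring order: oxolane (step 4), then oxirane (step 10).

Assumption: (2R,5R)-2,5-diphenylpyrrolidine is taken to give the (S)-α-chloroaldehyde (if the sense is opposite, its enantiomer is used and nothing else changes); atom labels follow HC1≡C2–C3=C4–C5–C6(O)–C7–C8–C9(Br)–C10(O)–C11–C12(Br)–C13(O)–C14–C15, and the target is (3E,6S,7R,9S,10R,12S,13R) with a cis-oxirane and a 2,5-cis-oxolane whose ring Br is trans to ethyl.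

Step 1
Reactants: 1 butanal
Product: 2 (S)-2-chlorobutanal
Conditions: NCS, (2R,5R)-2,5-diphenylpyrrolidine (10 mol %), CH2Cl2, 0 °C to rt; pentane, filter; solution used at once
Reagents that add atoms: N-chlorosuccinimide, O=C1CCC(=O)N1Cl
Why: Enamine-mediated organocatalytic α-chlorination, in which the C2-symmetric pyrrolidine shields one enamine face so that Cl+ is delivered to give the (S)-chloride (future C13, inverted later) in about 90–95% ee.

Step 2
Reactants: 2 (S)-2-chlorobutanal; 3 1,1-dimethoxypropan-2-one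
Product: 5 (4R,5S)-5-chloro-4-hydroxy-1,1-dimethoxyheptan-2-one, via lithium enolate 4 (not isolated)
Conditions: 3, LDA, THF, −78 °C; then 2, −78 °C; AcOH quench at −78 °C
Reagents that add atoms: lithium diisopropylamide, [Li]N(C(C)C)C(C)C (its Li is in 4 only)
Why: Chloro-aldol reaction of a kinetic methyl-ketone lithium enolate, which attacks the Cornforth (polar Felkin–Anh) conformer of the α-chloroaldehyde to give the 1,2-anti chlorohydrin and so sets C12 as R (typically >10:1), the cold acidic quench preventing epoxide closure or retro-aldol.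

Step 3
Reactants: 5 (4R,5S)-5-chloro-4-hydroxy-1,1-dimethoxyheptan-2-one
Product: 6 (2R,4R,5S)-5-chloro-1,1-dimethoxyheptane-2,4-diol
Conditions: Me4NBH(OAc)3, MeCN/AcOH (1:1), −40 to −20 °C
Reagents that add atoms: none
Why: Evans–Saksena reduction, in which the C12 hydroxyl binds boron and delivers hydride intramolecularly through a chair transition state to give the 1,3-anti diol and thereby C10 as R.

Step 4
Reactants: 6 (2R,4R,5S)-5-chloro-1,1-dimethoxyheptane-2,4-diol
Product: 7 (2R,3R,5R)-5-(dimethoxymethyl)-2-ethyloxolan-3-ol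
Conditions: AgOTf, Ag2O, THF, 50 °C
Reagents that add atoms: none
Why: Silver-assisted 5-exo-tet SN2 cycloetherification (intramolecular Williamson type), in which the C10 hydroxyl displaces the secondary chloride with clean inversion at C13 (S to R), so the all-cis 2,5-disubstituted oxolan-3-ol follows stereospecifically from the centres already set while Ag2O buffers the acid and spares the acetal.

Step 5
Reactants: 7 (2R,3R,5R)-5-(dimethoxymethyl)-2-ethyloxolan-3-ol
Product: 8 (2R,3S,5R)-3-bromo-5-(dimethoxymethyl)-2-ethyloxolane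
Conditions: CBr4, P(n-Oct)3, toluene, 70 °C
Reagents that add atoms: carbon tetrabromide, BrC(Br)(Br)Br
Why: Appel-type deoxybromination, in which bromide attacks the alkoxyphosphonium ion from the open face opposite the ethyl and C5 substituents in an SN2 step with inversion, giving the C12 bromide (S) trans to ethyl.

Step 6
Reactants: 8 (2R,3S,5R)-3-bromo-5-(dimethoxymethyl)-2-ethyloxolane
Product: 9 (2R,4S,5R)-4-bromo-5-ethyloxolane-2-carbaldehyde
Conditions: TFA/H2O (4:1), CH2Cl2, 0 °C to rt; dried azeotropically, used crude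
Reagents that add atoms: water, O
Why: Acid-catalysed acetal hydrolysis unmasks the C9 aldehyde while the C–Br bond and the ring ether are inert, and immediate use avoids epimerisation at C10.

Step 7
Reactants: 9 (2R,4S,5R)-4-bromo-5-ethyloxolane-2-carbaldehyde; 10 allyltributylstannane
Product: 11 (1R)-1-[(2R,4S,5R)-4-bromo-5-ethyloxolan-2-yl]but-3-en-1-ol
Conditions: MgBr2·OEt2, CH2Cl2, −78 °C; then 10, −78 to 0 °C
Reagents that add atoms: none
Why: Keck chelation-controlled allylation, in which MgBr2 bridges the aldehyde and ring oxygens (Cram chelate) and the allylstannane adds from the face opposite the ring CH2 to give the syn (threo) carbinol, C9 = R, typically ≥10:1.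

Step 8
Reactants: 11 (1R)-1-[(2R,4S,5R)-4-bromo-5-ethyloxolan-2-yl]but-3-en-1-ol
Product: 12 (2R,3S,5R)-3-bromo-5-[(1S)-1-bromobut-3-en-1-yl]-2-ethyloxolane
Conditions: CBr4, P(n-Oct)3, toluene, 70 °C
Reagents that add atoms: carbon tetrabromide, BrC(Br)(Br)Br
Why: A second Appel-type SN2 deoxybromination with inversion turns the (9R)-carbinol into the (9S)-bromide anti to the ring oxygen, leaving the ring bromide and the terminal alkene untouched.

Step 9
Reactants: 12 (2R,3S,5R)-3-bromo-5-[(1S)-1-bromobut-3-en-1-yl]-2-ethyloxolane; 13 (Z)-but-2-ene-1,4-diol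
Product: 14 (2Z,5S)-5-bromo-5-[(2R,4S,5R)-4-bromo-5-ethyloxolan-2-yl]pent-2-en-1-ol
Conditions: 13 (3 equiv), Ru 3,6-dichlorobenzene-1,2-dithiolate NHC carbene catalyst (5 mol %), THF, 22 °C
Reagents that add atoms: none
Why: Catalytic Z-selective (stereoretentive) cross-metathesis, in which the dithiolate ligand enforces a side-bound metallacyclobutane with syn substituents so that the new C6=C7 bond forms >95:5 Z and already carries the allylic hydroxyl needed for the next step.

Step 10
Reactants: 14 (2Z,5S)-5-bromo-5-[(2R,4S,5R)-4-bromo-5-ethyloxolan-2-yl]pent-2-en-1-ol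
Product: 15 [(2S,3R)-3-{(2S)-2-bromo-2-[(2R,4S,5R)-4-bromo-5-ethyloxolan-2-yl]ethyl}oxiran-2-yl]methanol
Conditions: Ti(OiPr)4, L-(+)-diethyl tartrate, t-BuOOH, 4 Å MS, CH2Cl2, −20 °C
Reagents that add atoms: tert-butyl hydroperoxide, CC(C)(C)OO
Why: Katsuki–Sharpless asymmetric epoxidation, in which the titanium L-(+)-tartrate complex delivers oxygen to one face of the Z-allylic alcohol under reagent control to give the (2S,3R) cis-epoxide (C6 = S, C7 = R), the alkyl bromides being inert.

Step 11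
Reactants: 15 [(2S,3R)-3-{(2S)-2-bromo-2-[(2R,4S,5R)-4-bromo-5-ethyloxolan-2-yl]ethyl}oxiran-2-yl]methanol; 16 vinylmagnesium bromide
Product: 18 (2R,3S)-2-{(2S)-2-bromo-2-[(2R,4S,5R)-4-bromo-5-ethyloxolan-2-yl]ethyl}-3-(prop-2-en-1-yl)oxirane, via epoxy triflate 17 (not isolated)
Conditions: Tf2O, 2,6-lutidine, CH2Cl2, −78 °C; then 16, CuI (20 mol %), Et2O/THF, −78 to −40 °C, cold quench
Reagents that add atoms: trifluoromethanesulfonic anhydride, O=S(=O)(OS(=O)(=O)C(F)(F)F)C(F)(F)F (its CF3SO2 group is in 17 only)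
Why: Copper-catalysed SN2 coupling of a Grignard reagent with a primary triflate, which at −78 °C is displaced far faster than the disubstituted epoxide or the secondary bromides react, so C4 is joined to C5 without touching any stereocentre.

Step 12
Reactants: 18 (2R,3S)-2-{(2S)-2-bromo-2-[(2R,4S,5R)-4-bromo-5-ethyloxolan-2-yl]ethyl}-3-(prop-2-en-1-yl)oxirane; 19 (E)-but-2-enal
Product: 20 (2E)-4-[(2S,3R)-3-{(2S)-2-bromo-2-[(2R,4S,5R)-4-bromo-5-ethyloxolan-2-yl]ethyl}oxiran-2-yl]but-2-enal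
Conditions: 19 (5 equiv), Grubbs II (5 mol %), CH2Cl2, 40 °C
Reagents that add atoms: none
Why: Olefin cross-metathesis of a terminal alkene with an electron-poor partner is thermodynamically E-selective (>15:1) and exchanges the terminal CH2 for CH–CHO under neutral conditions that spare epoxide and bromides.

Step 13
Reactants: 20 (2E)-4-[(2S,3R)-3-{(2S)-2-bromo-2-[(2R,4S,5R)-4-bromo-5-ethyloxolan-2-yl]ethyl}oxiran-2-yl]but-2-enal
Product: 21 (2R,3S,5R)-3-bromo-5-[(1S)-1-bromo-2-{(2R,3S)-3-[(2E)-pent-2-en-4-yn-1-yl]oxiran-2-yl}ethyl]-2-ethyloxolane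
Conditions: TMSCHN2, n-BuLi, THF, −78 °C; then 20, −78 to 0 °C
Reagents that add atoms: (trimethylsilyl)diazomethane, C[Si](C)(C)C=[N+]=[N-]
Why: Colvin rearrangement, in which 1,2-addition of lithiated TMS-diazomethane to the enal, Peterson-type loss of silanolate, loss of N2 and 1,2-hydride shift of the alkylidene carbene give the terminal alkyne with the E-alkene and all stereocentres intact.

**Compound list**
1 | butanal | CCCC=O | starting material
2 | (S)-2-chlorobutanal | O=C[C@@H](Cl)CC | intermediate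
3 | 1,1-dimethoxypropan-2-one | COC(OC)C(C)=O | starting material
4 | lithium 3,3-dimethoxyprop-1-en-2-olate | COC(OC)C(=C)O[Li] | intermediate
5 | (4R,5S)-5-chloro-4-hydroxy-1,1-dimethoxyheptan-2-one | COC(OC)C(=O)C[C@@H](O)[C@@H](Cl)CC | intermediate
6 | (2R,4R,5S)-5-chloro-1,1-dimethoxyheptane-2,4-diol | COC(OC)[C@H](O)C[C@@H](O)[C@@H](Cl)CC | intermediate
7 | (2R,3R,5R)-5-(dimethoxymethyl)-2-ethyloxolan-3-ol | COC(OC)[C@H]1C[C@@H](O)[C@@H](CC)O1 | intermediate
8 | (2R,3S,5R)-3-bromo-5-(dimethoxymethyl)-2-ethyloxolane | COC(OC)[C@H]1C[C@H](Br)[C@@H](CC)O1 | intermediate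
9 | (2R,4S,5R)-4-bromo-5-ethyloxolane-2-carbaldehyde | O=C[C@H]1C[C@H](Br)[C@@H](CC)O1 | intermediate
10 | allyltributylstannane | C=CC[Sn](CCCC)(CCCC)CCCC | starting material
11 | (1R)-1-[(2R,4S,5R)-4-bromo-5-ethyloxolan-2-yl]but-3-en-1-ol | C=CC[C@@H](O)[C@H]1C[C@H](Br)[C@@H](CC)O1 | intermediate
12 | (2R,3S,5R)-3-bromo-5-[(1S)-1-bromobut-3-en-1-yl]-2-ethyloxolane | C=CC[C@H](Br)[C@H]1C[C@H](Br)[C@@H](CC)O1 | intermediate
13 | (Z)-but-2-ene-1,4-diol | OC/C=C\CO | starting material
14 | (2Z,5S)-5-bromo-5-[(2R,4S,5R)-4-bromo-5-ethyloxolan-2-yl]pent-2-en-1-ol | OC/C=C\C[C@H](Br)[C@H]1C[C@H](Br)[C@@H](CC)O1 | intermediate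
15 | [(2S,3R)-3-{(2S)-2-bromo-2-[(2R,4S,5R)-4-bromo-5-ethyloxolan-2-yl]ethyl}oxiran-2-yl]methanol | OC[C@@H]1O[C@@H]1C[C@H](Br)[C@H]1C[C@H](Br)[C@@H](CC)O1 | intermediate
16 | vinylmagnesium bromide | C=C[Mg]Br | starting material
17 | [(2S,3R)-3-{(2S)-2-bromo-2-[(2R,4S,5R)-4-bromo-5-ethyloxolan-2-yl]ethyl}oxiran-2-yl]methyl trifluoromethanesulfonate | FC(F)(F)S(=O)(=O)OC[C@@H]1O[C@@H]1C[C@H](Br)[C@H]1C[C@H](Br)[C@@H](CC)O1 | intermediate
18 | (2R,3S)-2-{(2S)-2-bromo-2-[(2R,4S,5R)-4-bromo-5-ethyloxolan-2-yl]ethyl}-3-(prop-2-en-1-yl)oxirane | C=CC[C@@H]1O[C@@H]1C[C@H](Br)[C@H]1C[C@H](Br)[C@@H](CC)O1 | intermediate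
19 | (E)-but-2-enal | C/C=C/C=O | starting material
20 | (2E)-4-[(2S,3R)-3-{(2S)-2-bromo-2-[(2R,4S,5R)-4-bromo-5-ethyloxolan-2-yl]ethyl}oxiran-2-yl]but-2-enal | O=C/C=C/C[C@@H]1O[C@@H]1C[C@H](Br)[C@H]1C[C@H](Br)[C@@H](CC)O1 | intermediate
21 | (2R,3S,5R)-3-bromo-5-[(1S)-1-bromo-2-{(2R,3S)-3-[(2E)-pent-2-en-4-yn-1-yl]oxiran-2-yl}ethyl]-2-ethyloxolane | C#C/C=C/C[C@@H]1O[C@@H]1C[C@H](Br)[C@H]1C[C@H](Br)[C@@H](CC)O1 | target

**Totals**
Total step count: 13. Longest linear sequence: 13 steps (1 to 21); all other inputs are commercial.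

**Steps most likely to fail**

Step 8 (deoxybromination at C9). The carbinol sits next to the ring oxygen and is homoallylic, so the phosphonium intermediate can eliminate to a diene or be captured by the ring oxygen (retention or ring expansion). The fallback sets out from 11 and separates activation from substitution. The alcohol is converted with chloromethanesulfonyl chloride and 2,6-lutidine (CH2Cl2, 0 °C) into the isolable sulfonate (1R)-1-[(2R,4S,5R)-4-bromo-5-ethyloxolan-2-yl]but-3-en-1-yl chloromethanesulfonate F1. This is then displaced in a separate SN2 step by LiBr in THF at 50 °C, with no phosphine or phosphonium species present, and the route is rejoined at 12.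

Step 11 (vinyl transfer to the epoxy triflate). A vinyl copper species may be too sluggish, or magnesium halide may open the oxirane. The fallback sets out from 15, passes through the same triflate 17 and uses an sp nucleophile. Lithium (trimethylsilyl)acetylide in THF/DMPU at −78 °C gives trimethyl{3-[(2S,3R)-3-{(2S)-2-bromo-2-[(2R,4S,5R)-4-bromo-5-ethyloxolan-2-yl]ethyl}oxiran-2-yl]prop-1-yn-1-yl}silane F2. K2CO3 in MeOH removes the silyl group to give (2R,3S)-2-{(2S)-2-bromo-2-[(2R,4S,5R)-4-bromo-5-ethyloxolan-2-yl]ethyl}-3-(prop-2-yn-1-yl)oxirane F3. Lindlar semi-hydrogenation (H2, Pd/CaCO3–Pb, quinoline) then brings the route back at 18.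

Step 13 (Colvin homologation). The enal 20 has acidic γ-hydrogens next to the oxirane, so a strong base can trigger vinylogous enolisation and epoxide opening. The fallback sets out from 18 and avoids both the enal and the strong base. Cross-metathesis with vinylboronic acid pinacol ester (Grubbs II, CH2Cl2, 40 °C) gives 2-[(1E)-3-[(2S,3R)-3-{(2S)-2-bromo-2-[(2R,4S,5R)-4-bromo-5-ethyloxolan-2-yl]ethyl}oxiran-2-yl]prop-1-en-1-yl]-4,4,5,5-tetramethyl-1,3,2-dioxaborolane F4. Suzuki–Miyaura coupling with (bromoethynyl)triisopropylsilane (Pd(PPh3)4, aq. K3PO4, THF, 40 °C) gives [(3E)-5-[(2S,3R)-3-{(2S)-2-bromo-2-[(2R,4S,5R)-4-bromo-5-ethyloxolan-2-yl]ethyl}oxiran-2-yl]pent-3-en-1-yn-1-yl]tri(propan-2-yl)silane F5. TBAF in THF at 0 °C then gives 21.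

**Further compounds**
F1 | step 8 | (1R)-1-[(2R,4S,5R)-4-bromo-5-ethyloxolan-2-yl]but-3-en-1-yl chloromethanesulfonate | C=CC[C@@H](OS(=O)(=O)CCl)[C@H]1C[C@H](Br)[C@@H](CC)O1
F2 | step 11 | trimethyl{3-[(2S,3R)-3-{(2S)-2-bromo-2-[(2R,4S,5R)-4-bromo-5-ethyloxolan-2-yl]ethyl}oxiran-2-yl]prop-1-yn-1-yl}silane | C[Si](C)(C)C#CC[C@@H]1O[C@@H]1C[C@H](Br)[C@H]1C[C@H](Br)[C@@H](CC)O1
F3 | step 11 | (2R,3S)-2-{(2S)-2-bromo-2-[(2R,4S,5R)-4-bromo-5-ethyloxolan-2-yl]ethyl}-3-(prop-2-yn-1-yl)oxirane | C#CC[C@@H]1O[C@@H]1C[C@H](Br)[C@H]1C[C@H](Br)[C@@H](CC)O1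
F4 | step 13 | 2-[(1E)-3-[(2S,3R)-3-{(2S)-2-bromo-2-[(2R,4S,5R)-4-bromo-5-ethyloxolan-2-yl]ethyl}oxiran-2-yl]prop-1-en-1-yl]-4,4,5,5-tetramethyl-1,3,2-dioxaborolane | CC1(C)OB(OC1(C)C)/C=C/C[C@@H]1O[C@@H]1C[C@H](Br)[C@H]1C[C@H](Br)[C@@H](CC)O1
F5 | step 13 | [(3E)-5-[(2S,3R)-3-{(2S)-2-bromo-2-[(2R,4S,5R)-4-bromo-5-ethyloxolan-2-yl]ethyl}oxiran-2-yl]pent-3-en-1-yn-1-yl]tri(propan-2-yl)silane | CC(C)[Si](C(C)C)(C(C)C)C#C/C=C/C[C@@H]1O[C@@H]1C[C@H](Br)[C@H]1C[C@H](Br)[C@@H](CC)O1
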